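**Plan**

1. Retrosynthetically, the carboxylic acid of ring B (the benzoic acid ring) is first masked as an allyl ester. Ring A (the chlorinated benzoyl ring: C1' bearing the ester carbonyl C7', C2' OH, C3' Cl, C4' OMe, C5' H, C6' pentyl) is then cut at C3'–C4' and C1'–C6'.
2. Enabling feature: ring A has oxygen on C2' and C4', chlorine on C3' between them and carbon on C1' and C6'. This is the pattern of a 4-chloroacetoacetate (C7', C1', C2', C3'), already esterified to O4 of ring B, condensed with a three-carbon unit at the oxidation level of 3-oxooctanoic acid (C4', C5', C6').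
3. Further cuts: the O4–C7' depside bond (allyl olivetolate plus chloroacetylketene from Meldrum's acid and chloroacetyl chloride) and C4'–C5' of the keto ketene acetal (hexanoyl chloride plus 1,1-dimethoxyethene).
4. Forward: ring B is bought as olivetolic acid, then esterified, acylated on O4 and silylated to the diene. Ring A, the only ring made, arises in one TiCl4-promoted cyclocondensation, and deallylation ends the route.
5. Stereochemistry: the target has no stereocentre. What must be controlled is regiochemistry: O4 against O2 in the acylation, and the orientation of the two partners in the ring-forming step.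

Key step: step 7

Remark: 1,1-dimethoxyethene is taken to be a catalogue reagent.
Remark: the enol ether double bonds and the transient sp3 centres of the silylated and open-chain intermediates form without control and are drawn without configuration, because all of them vanish when ring A aromatises.

**Route**

Step 1
Reactants: 1 olivetolic acid (2,4-dihydroxy-6-pentylbenzoic acid)
Product: 2 allyl 2,4-dihydroxy-6-pentylbenzoate
Conditions: allyl bromide (1.05 equiv), KHCO3 (1.2 equiv), DMF, 20 °C
Reagents that add atoms: allyl bromide, C=CCBr
Why: Carboxylate O-alkylation (SN2): KHCO3 deprotonates only the carboxylic acid, so allyl bromide should esterify it and leave both phenols free, and room temperature avoids decarboxylation of the β-resorcylic acid.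

Step 2
Reactants: 3 Meldrum's acid (2,2-dimethyl-1,3-dioxane-4,6-dione); 4 chloroacetyl chloride
Product: 5 5-(2-chloro-1-hydroxyethylidene)-2,2-dimethyl-1,3-dioxane-4,6-dione (chloroacetyl Meldrum's acid)
Conditions: pyridine (2 equiv), CH2Cl2, 0 → 20 °C; cold dilute aq. HCl wash; used crude
Reagents that add atoms: none
Why: C-acylation of Meldrum's acid: the pyridine-generated enolate of 3 attacks the acid chloride carbonyl much faster than the CH2Cl carbon, and the product is held as its hydrogen-bonded enol.

Step 3
Reactants: 2 allyl 2,4-dihydroxy-6-pentylbenzoate; 5 chloroacetyl Meldrum's acid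
Product: 7 allyl 4-[(4-chloro-3-oxobutanoyl)oxy]-2-hydroxy-6-pentylbenzoate, via chloroacetylketene 6 (not isolated)
Conditions: toluene, 110 °C, 2–3 h
Reagents that add atoms: none
Why: Thermal fragmentation of the acyl Meldrum's acid (retro-[4+2]) releases acetone, CO2 and the acylketene, which the phenol traps (acylketene acylation); O4 is the free and more nucleophilic hydroxyl, whereas O2 is hydrogen-bonded to and flanked by the ester, so the 4-ester should dominate.

Step 4
Reactants: 7 allyl 4-[(4-chloro-3-oxobutanoyl)oxy]-2-hydroxy-6-pentylbenzoate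
Product: 8 allyl 4-{[4-chloro-3-(trimethylsilyloxy)but-2-enoyl]oxy}-6-pentyl-2-(trimethylsilyloxy)benzoate
Conditions: Me3SiCl (3 equiv), Et3N (3 equiv), toluene, 20 °C, 48 h; filtration under argon, used crude
Reagents that add atoms: chlorotrimethylsilane, C[Si](C)(C)Cl
Why: Amine-mediated O-silylation: the acidic β-keto ester is converted into its silyl enol ether and the salicylate phenol into its silyl ether, which removes both acidic protons before the strong-base step.

Step 5
Reactants: 8 allyl 4-{[4-chloro-3-(trimethylsilyloxy)but-2-enoyl]oxy}-6-pentyl-2-(trimethylsilyloxy)benzoate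
Product: 9 allyl 4-{[4-chloro-1,3-bis(trimethylsilyloxy)buta-1,3-dien-1-yl]oxy}-6-pentyl-2-(trimethylsilyloxy)benzoate
Conditions: LiN(i-Pr)2 (1.1 equiv), THF, −78 °C, 1 h; Me3SiCl (1.3 equiv), −78 → 20 °C; used crude
Reagents that add atoms: chlorotrimethylsilane, C[Si](C)(C)Cl
Why: Kinetic γ-deprotonation of the vinylogous ester at CH2Cl and O-silylation of the dienolate give the silyl ketene acetal (the standard preparation of 4-chloro-1,3-bis(silyloxy)dienes), and keeping the aryl ester dienolate at −78 °C until it is silylated should suppress loss of aryloxide to a ketene.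

Step 6
Reactants: 10 hexanoyl chloride; 11 1,1-dimethoxyethene (2.2 equiv)
Product: 12 1,1-dimethoxyoct-1-en-3-one
Conditions: Et2O, 0 → 20 °C; bulb-to-bulb distillation
Reagents that add atoms: none
Why: McElvain acylation of a ketene acetal: the nucleophilic CH2 carbon of 11 attacks the acid chloride and a second equivalent of 11 takes up the HCl (ending as methyl acetate and chloromethane), so no amine is present that could turn hexanoyl chloride into a ketene.

Step 7
Reactants: 9 allyl 4-{[4-chloro-1,3-bis(trimethylsilyloxy)buta-1,3-dien-1-yl]oxy}-6-pentyl-2-(trimethylsilyloxy)benzoate; 12 1,1-dimethoxyoct-1-en-3-one (1.2 equiv)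
Product: 15 allyl 4-[(3-chloro-2-hydroxy-4-methoxy-6-pentylbenzoyl)oxy]-2-hydroxy-6-pentylbenzoate, via open-chain methoxy enone adduct 13 (not isolated), via cyclic aldol adduct 14 (not isolated)
Conditions: TiCl4 (1.1 equiv), CH2Cl2, −78 → 20 °C, 20 h; then 1 M aq. HCl
Reagents that add atoms: none
Why: TiCl4 binds the enone carbonyl of 12 and makes the ketene acetal carbon the preferred electrophilic site; the terminal CHCl carbon of diene 9, its most nucleophilic position, adds there in a vinylogous Mukaiyama–Michael step, and loss of methoxide restores a β-methoxy enone (13), which forms C3'–C4'. The remaining silyl ketene acetal carbon (C1') then attacks the titanium-bound ketone C6' in a Mukaiyama aldol step, a 6-(enolexo)-exo-trig closure that gives ring A as aldol 14, and loss of water followed by enolisation aromatises it. The closest known reaction type is the TiCl4-mediated formal [3+3] cyclocondensation of 1,3-bis(silyloxy)buta-1,3-dienes, 4-chloro dienes included, with 3-oxo ketene acetals or 3-silyloxy enones to give salicylates. No stereocentre is set, since the transient sp3 centres at C1', C3' and C6' are erased on aromatisation. The selectivity needed is regiochemical (terminal diene carbon to ketene acetal carbon, internal carbon to ketone), and it rests on the built-in difference between the two nucleophilic and the two electrophilic carbons, which places Cl on C3' between the oxygens, OMe on C4' and pentyl on C6'. The depside ester, the allyl ester and the ring B silyl ether should be spectators between −78 and 20 °C, and the acidic work-up frees the ring B phenol.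

Step 8
Reactants: 15 allyl 4-[(3-chloro-2-hydroxy-4-methoxy-6-pentylbenzoyl)oxy]-2-hydroxy-6-pentylbenzoate
Product: 16 4-[(3-chloro-2-hydroxy-4-methoxy-6-pentylbenzoyl)oxy]-2-hydroxy-6-pentylbenzoic acid (CNP0310773.0)
Conditions: Pd(PPh3)4 (5 mol %), morpholine (3 equiv), THF, 20 °C; then cold dilute aq. HCl
Reagents that add atoms: none
Why: Tsuji–Trost-type deallylation: zerovalent palladium ionises the allyl ester to a π-allyl palladium carboxylate and morpholine captures the allyl group, conditions under which the aryl chloride, the methyl ether and the depside ester (its carbonyl shielded by the 2'-OH and 6'-pentyl groups) should stay intact.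

**Compound list**

1 | olivetolic acid (2,4-dihydroxy-6-pentylbenzoic acid) | CCCCCc1cc(O)cc(O)c1C(=O)O | starting material
2 | allyl 2,4-dihydroxy-6-pentylbenzoate | C=CCOC(=O)c1c(O)cc(O)cc1CCCCC | intermediate
3 | Meldrum's acid (2,2-dimethyl-1,3-dioxane-4,6-dione) | CC1(C)OC(=O)CC(=O)O1 | starting material
4 | chloroacetyl chloride | ClCC(=O)Cl | starting material
5 | 5-(2-chloro-1-hydroxyethylidene)-2,2-dimethyl-1,3-dioxane-4,6-dione | CC1(C)OC(=O)C(=C(O)CCl)C(=O)O1 | intermediate
6 | chloroacetylketene (4-chlorobut-1-ene-1,3-dione; formed in the flask) | O=C=CC(=O)CCl | intermediate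
7 | allyl 4-[(4-chloro-3-oxobutanoyl)oxy]-2-hydroxy-6-pentylbenzoate | C=CCOC(=O)c1c(O)cc(OC(=O)CC(=O)CCl)cc1CCCCC | intermediate
8 | allyl 4-{[4-chloro-3-(trimethylsilyloxy)but-2-enoyl]oxy}-6-pentyl-2-(trimethylsilyloxy)benzoate | C=CCOC(=O)c1c(O[Si](C)(C)C)cc(OC(=O)C=C(O[Si](C)(C)C)CCl)cc1CCCCC | intermediate
9 | allyl 4-{[4-chloro-1,3-bis(trimethylsilyloxy)buta-1,3-dien-1-yl]oxy}-6-pentyl-2-(trimethylsilyloxy)benzoate | C=CCOC(=O)c1c(O[Si](C)(C)C)cc(OC(O[Si](C)(C)C)=CC(O[Si](C)(C)C)=CCl)cc1CCCCC | intermediate
10 | hexanoyl chloride | CCCCCC(=O)Cl | starting material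
11 | 1,1-dimethoxyethene | C=C(OC)OC | starting material
12 | 1,1-dimethoxyoct-1-en-3-one | CCCCCC(=O)C=C(OC)OC | intermediate
13 | allyl 4-{[4-chloro-5-methoxy-3,7-dioxo-1-(trimethylsilyloxy)dodeca-1,5-dien-1-yl]oxy}-6-pentyl-2-(trimethylsilyloxy)benzoate (formed in the flask) | C=CCOC(=O)c1c(O[Si](C)(C)C)cc(OC(O[Si](C)(C)C)=CC(=O)C(Cl)C(OC)=CC(=O)CCCCC)cc1CCCCC | intermediate
14 | allyl 4-{[(3-chloro-6-hydroxy-4-methoxy-2-oxo-6-pentylcyclohex-4-en-1-yl)carbonyl]oxy}-6-pentyl-2-(trimethylsilyloxy)benzoate (formed in the flask, drawn as the free alcohol) | C=CCOC(=O)c1c(O[Si](C)(C)C)cc(OC(=O)C2C(=O)C(Cl)C(OC)=CC2(O)CCCCC)cc1CCCCC | intermediate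
15 | allyl 4-[(3-chloro-2-hydroxy-4-methoxy-6-pentylbenzoyl)oxy]-2-hydroxy-6-pentylbenzoate | C=CCOC(=O)c1c(O)cc(OC(=O)c2c(CCCCC)cc(OC)c(Cl)c2O)cc1CCCCC | intermediate
16 | 4-[(3-chloro-2-hydroxy-4-methoxy-6-pentylbenzoyl)oxy]-2-hydroxy-6-pentylbenzoic acid | CCCCCc1cc(OC(=O)c2c(CCCCC)cc(OC)c(Cl)c2O)cc(O)c1C(=O)O | target

**Step count and risks**

Total step count: 8. Longest linear sequence: 6 steps (steps 1, 3, 4, 5, 7 and 8 from olivetolic acid; steps 2 and 6 are side branches).

Steps most likely to fail:

1. Step 7. The aryloxy silyl ketene acetal may be too weak a nucleophile for the ring closure, so the sequence could stall at the open-chain stage. TiCl4 held by the ring B salicylate may also cleave or transfer the depside acyl group. The fallback sets out from 5 and returns at 15: ring A is made by the same cyclocondensation in the well-precedented alkyl ester series, and the depside bond is formed afterwards. Compound 5 is heated with allyl alcohol in toluene to give allyl 4-chloro-3-oxobutanoate F1. Et3N/Me3SiCl converts it into allyl 4-chloro-3-(trimethylsilyloxy)but-2-enoate F2, and LiN(i-Pr)2/Me3SiCl at −78 °C into 1-(allyloxy)-4-chloro-1,3-bis(trimethylsilyloxy)buta-1,3-diene F3. TiCl4 with 12 in CH2Cl2 should give allyl 3-chloro-2-hydroxy-4-methoxy-6-pentylbenzoate F4, and Pd(PPh3)4/morpholine frees 3-chloro-2-hydroxy-4-methoxy-6-pentylbenzoic acid F5. Finally (CF3CO)2O in toluene condenses F5 with the 4-hydroxyl of 2 (mixed-anhydride depside esterification) to give 15.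

2. Step 5. The lithium dienolate of the aryl ester may fragment into aryloxide and a ketene, or the base may deprotonate the benzylic CH2 of the pentyl group ortho to the allyl ester. The fallback sets out from 7 and returns at 9, bypassing 8. The strong-base, two-stage route is given up for a single soft enolisation with Me3SiOTf (3.3 equiv) and Et3N in Et2O at 0 °C. This silylates the phenol and converts the β-keto ester directly into the 1,3-bis(silyloxy)diene without forming a metal dienolate, so no new compound arises.

3. Step 6. Chloride may demethylate the oxocarbenium intermediate to give the β-keto ester, or the keto ketene acetal may hydrolyse during isolation; supply of 1,1-dimethoxyethene is a further weak point. The fallback sets out from 10 and returns at 12 without any ketene acetal. Friedel–Crafts acylation of 1,1-dichloroethene with 10 and AlCl3 in CH2Cl2 gives 1,1,1-trichlorooctan-3-one F6, which loses HCl on washing with aq. Na2CO3 and distillation to give 1,1-dichlorooct-1-en-3-one F7. NaOMe (2 equiv) in MeOH at 0 °C then replaces both vinylic chlorides by addition–elimination to give 12.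

**Further compounds**

F1 | step 7 | allyl 4-chloro-3-oxobutanoate | C=CCOC(=O)CC(=O)CCl
F2 | step 7 | allyl 4-chloro-3-(trimethylsilyloxy)but-2-enoate | C=CCOC(=O)C=C(O[Si](C)(C)C)CCl
F3 | step 7 | 1-(allyloxy)-4-chloro-1,3-bis(trimethylsilyloxy)buta-1,3-diene | C=CCOC(O[Si](C)(C)C)=CC(O[Si](C)(C)C)=CCl
F4 | step 7 | allyl 3-chloro-2-hydroxy-4-methoxy-6-pentylbenzoate | C=CCOC(=O)c1c(CCCCC)cc(OC)c(Cl)c1O
F5 | step 7 | 3-chloro-2-hydroxy-4-methoxy-6-pentylbenzoic acid | CCCCCc1cc(OC)c(Cl)c(O)c1C(=O)O
F0 | step 5 | none | none
F6 | step 6 | 1,1,1-trichlorooctan-3-one | CCCCCC(=O)CC(Cl)(Cl)Cl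
F7 | step 6 | 1,1-dichlorooct-1-en-3-one | CCCCCC(=O)C=C(Cl)Cl
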